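**Plan**

- Numbering: ring A is the 4‑hydroxy‑3‑methoxyphenyl ring on C7, ring B is the 4‑acetyl‑2,6‑dimethoxyphenyl ring on the C8 oxygen, and C9 is the CH2OH carbon.
- Retrosynthesis cuts the C7–H bond first (carbinol back to aryl ketone, with C9 raised to an ethyl ester), then the C7–C8 bond (ester enolate plus ring A aroyl chloride), then the C8–O bond to ring B (phenol plus bromoacetate).
- Forward, no ring is made; the chain is joined in the order O–C8 (etherification), masking of the acetyl group as a dioxolane, C7–C8 (C‑acylation), C7–H (enzyme), then ester to C9 alcohol, debenzylation and ketal removal.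
- Enabling feature: C7 is a benzylic carbinol on ring A next to C8; at the ketone/ester level the C8 hydrogen lies between the C7 carbonyl, the C9 ester and the ring B ether oxygen and epimerises freely.
- Stereochemistry: C7 (R) and C8 (S in the target) are both set in one ketoreductase dynamic kinetic reduction, and no later step touches either centre.

Key step: step 5

Assumption: a ketoreductase that accepts the bulky 2‑aryloxy substrate and gives the anti isomer is taken to be obtainable by panel screening. The (2R,3R) descriptors of the hydroxy ester and the (7R,8S) descriptors of the target describe the same spatial arrangement, because the ester carbon outranks C7 at C8 whereas CH2OH does not.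

**Route**

Step 1
Reactants: 1 acetosyringone; 2 ethyl bromoacetate
Product: 3 ethyl 2-(4-acetyl-2,6-dimethoxyphenoxy)acetate
Conditions: K2CO3, acetone, reflux
Reagents that add atoms: none
Why: Williamson ether synthesis, in which the acidic para‑acyl phenol is deprotonated by K2CO3 and, although flanked by two methoxy groups, displaces bromide from the unhindered, carbonyl‑activated primary bromide in an SN2 reaction that leaves the methyl ketone untouched.

Step 2
Reactants: 3 ethyl 2-(4-acetyl-2,6-dimethoxyphenoxy)acetate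
Product: 4 ethyl 2-[2,6-dimethoxy-4-(2-methyl-1,3-dioxolan-2-yl)phenoxy]acetate
Conditions: HOCH2CH2OH (3 equiv), p-TsOH·H2O (5 mol%), toluene, reflux, Dean–Stark
Reagents that add atoms: ethylene glycol, OCCO
Why: Acid‑catalysed ketalisation driven by azeotropic removal of water converts the only ketone into a 1,3‑dioxolane, which removes the acidic acetyl hydrogens before the enolate chemistry of step 4 and ensures that C7 will later carry the only ketone.

Step 3
Reactants: 5 4-benzyloxy-3-methoxybenzoic acid (O‑benzylvanillic acid)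
Product: 6 4-benzyloxy-3-methoxybenzoyl chloride
Conditions: (COCl)2 (1.2 equiv), DMF (cat.), CH2Cl2, 0 °C → rt; concentrate
Reagents that add atoms: oxalyl chloride, ClC(=O)C(=O)Cl
Why: Acid chloride formation with oxalyl chloride under DMF catalysis proceeds at room temperature with only gaseous by‑products and does not touch the benzyl or methyl aryl ethers.

Step 4
Reactants: 4 ethyl 2-[2,6-dimethoxy-4-(2-methyl-1,3-dioxolan-2-yl)phenoxy]acetate; 6 4-benzyloxy-3-methoxybenzoyl chloride
Product: 9 ethyl (2RS)-3-(4-benzyloxy-3-methoxyphenyl)-2-[2,6-dimethoxy-4-(2-methyl-1,3-dioxolan-2-yl)phenoxy]-3-oxopropanoate, via lithium ester enolate 7 (not isolated), via lithium keto ester enolate 8 (not isolated)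
Conditions: LiN(i-Pr)2 (2.1 equiv), THF, −78 °C; then 6 (1.0 equiv), −78 → −40 °C; sat. aq NH4Cl
Reagents that add atoms: none
Why: Crossed Claisen‑type C‑acylation of a preformed lithium ester enolate by an aroyl chloride that cannot enolise, in which the second equivalent of amide base converts the more acidic product at once into enolate 8, shielding it from a second acylation until the buffered quench, and C8 arises racemic and stereolabile as intended.

Step 5
Reactants: 9 ethyl (2RS)-3-(4-benzyloxy-3-methoxyphenyl)-2-[2,6-dimethoxy-4-(2-methyl-1,3-dioxolan-2-yl)phenoxy]-3-oxopropanoate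
Product: 10 ethyl (2R,3R)-3-(4-benzyloxy-3-methoxyphenyl)-2-[2,6-dimethoxy-4-(2-methyl-1,3-dioxolan-2-yl)phenoxy]-3-hydroxypropanoate
Conditions: ketoreductase (anti‑selective hit from panel screening), NADP+ (cat.), i-PrOH (10% v/v), KH2PO4/K2HPO4 buffer (0.1 M, pH 7.0), MgSO4 (2 mM), DMSO (10% v/v), 30 °C
Reagents that add atoms: none
Why: The NADPH‑dependent ketoreductase binds the antipode of 9 that becomes (2R) in 10 and transfers hydride from the nicotinamide to the Si face of the C7 carbonyl (priorities O > C8 > aryl), the oxidised cofactor being reduced again by enzyme‑coupled oxidation of isopropanol to acetone. The closest known reaction type is the ketoreductase dynamic kinetic reduction of α‑substituted β‑keto esters. No ring is closed. C7 is set by the carbonyl face that the active site presents to the cofactor, and C8 by the preference of the enzyme for one antipode of the substrate. The step needs enantio‑, anti‑diastereo‑ and chemoselectivity at once: the C8 hydrogen lies between the C7 ketone, the C9 ester and the ring B ether oxygen, so the unreactive antipode should re‑equilibrate through the enol in neutral buffer faster than it is reduced, and the dioxolane leaves C7 as the only ketone. The anti (2R,3R) outcome depends on the enzyme and is to be secured by screening a ketoreductase panel on this substrate.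

Step 6
Reactants: 10 ethyl (2R,3R)-3-(4-benzyloxy-3-methoxyphenyl)-2-[2,6-dimethoxy-4-(2-methyl-1,3-dioxolan-2-yl)phenoxy]-3-hydroxypropanoate
Product: 11 (1R,2S)-1-(4-benzyloxy-3-methoxyphenyl)-2-[2,6-dimethoxy-4-(2-methyl-1,3-dioxolan-2-yl)phenoxy]propane-1,3-diol
Conditions: LiBH4 (2 equiv), THF, 0 °C → rt
Reagents that add atoms: none
Why: Hydride reduction of an ester by LiBH4, helped by the neighbouring oxygen atoms that bind lithium, spares the ketal and the benzyl ether and does not involve C7 or C8, the low temperature suppressing retro‑aldol cleavage and the change of the C8 descriptor from R to S being due only to the lower rank of CH2OH.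

Step 7
Reactants: 11 (1R,2S)-1-(4-benzyloxy-3-methoxyphenyl)-2-[2,6-dimethoxy-4-(2-methyl-1,3-dioxolan-2-yl)phenoxy]propane-1,3-diol
Product: 12 (1R,2S)-2-[2,6-dimethoxy-4-(2-methyl-1,3-dioxolan-2-yl)phenoxy]-1-(4-hydroxy-3-methoxyphenyl)propane-1,3-diol
Conditions: H2 (1 atm), 10% Pd/C, EtOAc/EtOH, rt
Reagents that add atoms: none
Why: Heterogeneous catalytic hydrogenolysis of the benzyl aryl ether under neutral conditions should leave the secondary benzylic alcohol at C7 and the alkyl aryl ether at C8 intact, while the ketal keeps the aryl ketone away from hydrogen.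

Step 8
Reactants: 12 (1R,2S)-2-[2,6-dimethoxy-4-(2-methyl-1,3-dioxolan-2-yl)phenoxy]-1-(4-hydroxy-3-methoxyphenyl)propane-1,3-diol
Product: 13 1-[4-{[(1R,2S)-1,3-dihydroxy-1-(4-hydroxy-3-methoxyphenyl)propan-2-yl]oxy}-3,5-dimethoxyphenyl]ethan-1-one
Conditions: 1 M aq. HCl/THF (1:5), 0 °C → rt
Reagents that add atoms: water, O
Why: Acid‑catalysed ketal hydrolysis through an aryl‑stabilised oxocarbenium ion takes place in dilute acid at room temperature, well below the acidity and temperature needed to ionise the C7 benzylic alcohol or cleave the C8 aryl ether, so both stereocentres should be retained.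

**Compound list**

1 | acetosyringone (1-(4-hydroxy-3,5-dimethoxyphenyl)ethan-1-one) | CC(=O)c1cc(OC)c(O)c(OC)c1 | starting material
2 | ethyl bromoacetate | CCOC(=O)CBr | starting material
3 | ethyl 2-(4-acetyl-2,6-dimethoxyphenoxy)acetate | CCOC(=O)COc1c(OC)cc(C(C)=O)cc1OC | intermediate
4 | ethyl 2-[2,6-dimethoxy-4-(2-methyl-1,3-dioxolan-2-yl)phenoxy]acetate | CCOC(=O)COc1c(OC)cc(C2(C)OCCO2)cc1OC | intermediate
5 | 4-benzyloxy-3-methoxybenzoic acid (O‑benzylvanillic acid) | COc1cc(C(=O)O)ccc1OCc1ccccc1 | starting material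
6 | 4-benzyloxy-3-methoxybenzoyl chloride | COc1cc(C(=O)Cl)ccc1OCc1ccccc1 | intermediate
7 | lithium ester enolate: lithium 1-ethoxy-2-[2,6-dimethoxy-4-(2-methyl-1,3-dioxolan-2-yl)phenoxy]ethen-1-olate (not isolated) | CCOC(O[Li])=COc1c(OC)cc(C2(C)OCCO2)cc1OC | intermediate
8 | lithium keto ester enolate: lithium 1-(4-benzyloxy-3-methoxyphenyl)-3-ethoxy-2-[2,6-dimethoxy-4-(2-methyl-1,3-dioxolan-2-yl)phenoxy]-3-oxoprop-1-en-1-olate (not isolated) | CCOC(=O)C(Oc1c(OC)cc(C2(C)OCCO2)cc1OC)=C(O[Li])c1ccc(OCc2ccccc2)c(OC)c1 | intermediate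
9 | ethyl (2RS)-3-(4-benzyloxy-3-methoxyphenyl)-2-[2,6-dimethoxy-4-(2-methyl-1,3-dioxolan-2-yl)phenoxy]-3-oxopropanoate (racemic, stereolabile at C2) | CCOC(=O)C(Oc1c(OC)cc(C2(C)OCCO2)cc1OC)C(=O)c1ccc(OCc2ccccc2)c(OC)c1 | intermediate
10 | ethyl (2R,3R)-3-(4-benzyloxy-3-methoxyphenyl)-2-[2,6-dimethoxy-4-(2-methyl-1,3-dioxolan-2-yl)phenoxy]-3-hydroxypropanoate | COc1cc([C@@H](O)[C@H](C(=O)OCC)Oc2c(OC)cc(C3(C)OCCO3)cc2OC)ccc1OCc1ccccc1 | intermediate
11 | (1R,2S)-1-(4-benzyloxy-3-methoxyphenyl)-2-[2,6-dimethoxy-4-(2-methyl-1,3-dioxolan-2-yl)phenoxy]propane-1,3-diol | COc1cc([C@@H](O)[C@H](CO)Oc2c(OC)cc(C3(C)OCCO3)cc2OC)ccc1OCc1ccccc1 | intermediate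
12 | (1R,2S)-2-[2,6-dimethoxy-4-(2-methyl-1,3-dioxolan-2-yl)phenoxy]-1-(4-hydroxy-3-methoxyphenyl)propane-1,3-diol | COc1cc([C@@H](O)[C@H](CO)Oc2c(OC)cc(C3(C)OCCO3)cc2OC)ccc1O | intermediate
13 | 1-[4-{[(1R,2S)-1,3-dihydroxy-1-(4-hydroxy-3-methoxyphenyl)propan-2-yl]oxy}-3,5-dimethoxyphenyl]ethan-1-one | COc1cc([C@@H](O)[C@H](CO)Oc2c(OC)cc(C(C)=O)cc2OC)ccc1O | target

**Step count**

Total steps: 8. Longest linear sequence: 7 steps (steps 1, 2, 4, 5, 6, 7, 8 from acetosyringone); step 3 is a one‑step side branch.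

**Steps most likely to fail**

Step 5 (enzymatic reduction). The panel may contain no enzyme that turns over a substrate with so large a 2‑aryloxy group. Alternatively, the active enzymes may pair the carbonyl face with the other C8 antipode and deliver the syn isomer. The fallback sets out from 9 and returns at 11. Transfer hydrogenation with dynamic kinetic resolution (RuCl(p-cymene)[(R,R)-TsDPEN], HCO2H/Et3N, CH2Cl2, 30 °C) is a chemocatalytic reaction known to convert 2‑alkoxy 3‑keto esters into syn hydroxy esters. It should give ethyl (2R,3S)-3-(4-benzyloxy-3-methoxyphenyl)-2-[2,6-dimethoxy-4-(2-methyl-1,3-dioxolan-2-yl)phenoxy]-3-hydroxypropanoate F1; the ligand antipode follows the usual aryl ketone model and would be confirmed on the product. LiBH4 in THF should then give the threo diol (1S,2S)-1-(4-benzyloxy-3-methoxyphenyl)-2-[2,6-dimethoxy-4-(2-methyl-1,3-dioxolan-2-yl)phenoxy]propane-1,3-diol F2. TBSCl and imidazole in CH2Cl2 should silylate the primary hydroxyl only, giving (1S,2S)-1-(4-benzyloxy-3-methoxyphenyl)-3-(tert-butyldimethylsilyloxy)-2-[2,6-dimethoxy-4-(2-methyl-1,3-dioxolan-2-yl)phenoxy]propan-1-ol F3. A Mitsunobu reaction (4‑nitrobenzoic acid, PPh3, DIAD, THF, 0 °C) should invert C7 and give (1R,2S)-1-(4-benzyloxy-3-methoxyphenyl)-3-(tert-butyldimethylsilyloxy)-2-[2,6-dimethoxy-4-(2-methyl-1,3-dioxolan-2-yl)phenoxy]propyl 4-nitrobenzoate F4. K2CO3 in MeOH should remove the nitrobenzoate to give (1R,2S)-1-(4-benzyloxy-3-methoxyphenyl)-3-(tert-butyldimethylsilyloxy)-2-[2,6-dimethoxy-4-(2-methyl-1,3-dioxolan-2-yl)phenoxy]propan-1-ol F5, and Bu4NF in THF should remove the silyl ether to reach 11.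

Step 4 (C‑acylation). O‑acylation or a second acylation of the product enolate, and self‑condensation of the ester enolate on warming, may erode the yield of the keto ester. The fallback sets out from 4 and returns at 9, replacing steps 3 and 4. Enolate 7, generated from 4 with LiN(i-Pr)2 in THF at −78 °C, is added to commercial 4-benzyloxy-3-methoxybenzaldehyde F6 in a lithium aldol reaction. This should give ethyl 3-(4-benzyloxy-3-methoxyphenyl)-2-[2,6-dimethoxy-4-(2-methyl-1,3-dioxolan-2-yl)phenoxy]-3-hydroxypropanoate F7 as a mixture of racemic diastereomers, whose composition does not matter. Oxidation of the benzylic alcohol with Dess–Martin periodinane (NaHCO3, CH2Cl2, rt) should then give 9.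

Step 2 (ketalisation). Under the same acid catalysis the glycol may exchange into the ethyl ester, and the electron‑rich aryl ketone may ketalise too slowly for full conversion. The fallback sets out from 1 and returns at 4, forming the ketal before any ester is present. Benzylation of 1 (BnBr, K2CO3, DMF) should give 1-(4-benzyloxy-3,5-dimethoxyphenyl)ethan-1-one F8. Ketalisation (ethylene glycol, p-TsOH·H2O, toluene, Dean–Stark) should give 2-(4-benzyloxy-3,5-dimethoxyphenyl)-2-methyl-1,3-dioxolane F9. Hydrogenolysis (H2, 10% Pd/C, EtOAc) should give 2,6-dimethoxy-4-(2-methyl-1,3-dioxolan-2-yl)phenol F10. Alkylation of this phenol with 2 (K2CO3, acetone, reflux) should give 4.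

**Further compounds**

F1 | step 5 | ethyl (2R,3S)-3-(4-benzyloxy-3-methoxyphenyl)-2-[2,6-dimethoxy-4-(2-methyl-1,3-dioxolan-2-yl)phenoxy]-3-hydroxypropanoate | COc1cc([C@H](O)[C@H](C(=O)OCC)Oc2c(OC)cc(C3(C)OCCO3)cc2OC)ccc1OCc1ccccc1
F2 | step 5 | (1S,2S)-1-(4-benzyloxy-3-methoxyphenyl)-2-[2,6-dimethoxy-4-(2-methyl-1,3-dioxolan-2-yl)phenoxy]propane-1,3-diol | COc1cc([C@H](O)[C@H](CO)Oc2c(OC)cc(C3(C)OCCO3)cc2OC)ccc1OCc1ccccc1
F3 | step 5 | (1S,2S)-1-(4-benzyloxy-3-methoxyphenyl)-3-(tert-butyldimethylsilyloxy)-2-[2,6-dimethoxy-4-(2-methyl-1,3-dioxolan-2-yl)phenoxy]propan-1-ol | COc1cc([C@H](O)[C@H](CO[Si](C)(C)C(C)(C)C)Oc2c(OC)cc(C3(C)OCCO3)cc2OC)ccc1OCc1ccccc1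
F4 | step 5 | (1R,2S)-1-(4-benzyloxy-3-methoxyphenyl)-3-(tert-butyldimethylsilyloxy)-2-[2,6-dimethoxy-4-(2-methyl-1,3-dioxolan-2-yl)phenoxy]propyl 4-nitrobenzoate | COc1cc([C@@H](OC(=O)c2ccc(cc2)[N+](=O)[O-])[C@H](CO[Si](C)(C)C(C)(C)C)Oc2c(OC)cc(C3(C)OCCO3)cc2OC)ccc1OCc1ccccc1
F5 | step 5 | (1R,2S)-1-(4-benzyloxy-3-methoxyphenyl)-3-(tert-butyldimethylsilyloxy)-2-[2,6-dimethoxy-4-(2-methyl-1,3-dioxolan-2-yl)phenoxy]propan-1-ol | COc1cc([C@@H](O)[C@H](CO[Si](C)(C)C(C)(C)C)Oc2c(OC)cc(C3(C)OCCO3)cc2OC)ccc1OCc1ccccc1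
F6 | step 4 | 4-benzyloxy-3-methoxybenzaldehyde (O‑benzylvanillin, purchased) | COc1cc(C=O)ccc1OCc1ccccc1
F7 | step 4 | ethyl 3-(4-benzyloxy-3-methoxyphenyl)-2-[2,6-dimethoxy-4-(2-methyl-1,3-dioxolan-2-yl)phenoxy]-3-hydroxypropanoate (mixture of racemic diastereomers) | CCOC(=O)C(Oc1c(OC)cc(C2(C)OCCO2)cc1OC)C(O)c1ccc(OCc2ccccc2)c(OC)c1
F8 | step 2 | 1-(4-benzyloxy-3,5-dimethoxyphenyl)ethan-1-one | CC(=O)c1cc(OC)c(OCc2ccccc2)c(OC)c1
F9 | step 2 | 2-(4-benzyloxy-3,5-dimethoxyphenyl)-2-methyl-1,3-dioxolane | CC1(OCCO1)c1cc(OC)c(OCc2ccccc2)c(OC)c1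
F10 | step 2 | 2,6-dimethoxy-4-(2-methyl-1,3-dioxolan-2-yl)phenol | CC1(OCCO1)c1cc(OC)c(O)c(OC)c1
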